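## The problem

The target 31 is a germacranolide. A ten-membered carbocycle (C1–C10) is fused across C6–C7 to a butenolide whose alkene is C7=C11, with the lactone oxygen on C6, an acetoxymethyl group (C13) on C11 and an (S)-2-methylglycidate on the C8 oxygen. The ring carries a trans-1,10-epoxide and a cis-4,5-epoxide, so seven stereocentres must be set (1R, 4R, 5S, 6S, 8S, 10R, 2'S). C4, C5 and C6 are contiguous and can control one another. C8 and the C1/C10 pair are insulated by methylene groups and C2' is remote, so these need reagent control or the chiral pool. Three groups will not survive rough treatment. The trisubstituted epoxides are opened by protic and strong Lewis acids, the glycidate ester is labile to nucleophiles and base, and the 13-acetoxy butenolide has an acidic γ-hydrogen at C6. Base at C6 can epimerise that centre, expel a leaving group from C5 or eject the C13 acetate. The central difficulty is closing a strained ten-membered carbocycle without oligomerisation or transannular reaction. The structure offers a retron for this: C6 is the γ-carbon of the butenolide C12(=O)–C11=C7–C6 and is bonded to C5, which bears oxygen and is flanked by the quaternary, oxygenated C4. Attack of a furan-2-olate equivalent through C6 on a C5 aldehyde therefore forms C5–C6, both oxygenated centres and the ring in one step, and the C4 oxygen can both direct that addition and become the epoxide oxygen.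

## Retrosynthesis

**Side chain (31 to 27 and 29).** The C8–O acyl bond is cut last, because the glycidate is the most fragile group and should meet as few reagents as possible. Alcohol 27 lacks one epoxide and one stereocentre, and acid 29 comes in one step from (R)-2-methylglycidol 28. The forward step must acylate a hindered secondary alcohol with a quaternary acid under mild conditions.

**Acetate and 4,5-epoxide (27 back to 22).** The C13 acetate is traced to a PMB ether, because an acyloxymethyl group on a furan-2-olate is a vinylogous leaving group and could not pass through the ring closure. The oxirane is cut at C5–O. The oxygen stays on C4 and C5 takes a mesylate (24, from 23), so closure inverts C5. A cis-epoxide therefore requires the 4,5-syn diol derivative, (4R,5R) in 22. The neighbouring option, epoxidising a 4Z alkene on the formed ring, would leave face selection to ring conformation alone.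

**Ring closure (22 to 21, key step).** The C5–C6 bond is cut. The other ring bonds are poorer choices: closure at C8–C9 by alkylation or at C1–C2 by cross-coupling would form the ring but no stereocentre, and would require C5 and C6 to be set on an open chain. The aldol cut gives an acyclic precursor 21 with two stereocentres fewer, built from a flat, aromatic 2-silyloxyfuran and a non-enolisable aldehyde. The forward reaction must deliver γ-attack, ring closure over oligomerisation, the 4,5-syn and 5,6-syn relationships, and tolerance of the 1,10-epoxide. These demands fix the protecting group on the C4 oxygen and the promoter. A silyl ether with BF3·OEt2 would react through a non-chelated Felkin–Anh arrangement, which leads to the 4,5-anti isomer and, after inversion, to the trans-epoxide. BF3 would also open the trisubstituted epoxide toward the tethered furan. A chelating PMB ether and MgBr2·OEt2 are therefore chosen.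

**Nucleophile and electrophile (21 back to 17).** The silyloxyfuran comes from butenolide 20 by soft enolisation. The aldehyde comes from the vinyl group of 18 by Lemieux–Johnson cleavage. This cleavage is possible only once the more electron-rich C1=C10 alkene has been converted to its epoxide, so the Shi epoxidation of 17 must come first. That step sets C1 and C10 by reagent control on an open chain, where the outcome is predictable.

**Butenolide from a furan (17 to 14).** The C12 carbonyl and the C6 methylene are traced to a 3,4-disubstituted furan. A furan is chosen as the carrier because the C8 acyl-anion chemistry below needs a ring that is neither acidic nor electrophilic. A butenolide bearing the dithiane would offer two competing γ-acidic sites (C6 and C8) and an ambident dienolate. The forward step must oxidise the furan at the α-carbon next to the CH2OPMB arm.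

**C8 and the C8–C9 bond (14 back to 9 and 4).** The C8 carbinol comes from ketone 12 by Corey–Bakshi–Shibata reduction. The ketone comes from dithiane 11, and 11 from alkylation of lithiated furyl dithiane 10 with allylic bromide 4 (Corey–Seebach). The alternatives are worse. Addition of an allyl metal derived from 4 to a C8 aldehyde would react at the γ-carbon and give the branched isomer. A C7–C8 coupling would need a β,γ-unsaturated aldehyde one carbon longer than 4.

**Fragments.** Bromide 4 derives from (R)-linalool 1, which supplies C4 with its oxygen and methyl group, the vinyl group as latent C5 aldehyde, and the (E)-methyl group that becomes C9. Dithiane 9 comes from 3,4-bis(hydroxymethyl)furan 5 and propane-1,3-dithiol 8. The symmetry of 5 is broken by monoprotection.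

## Roads not taken

**Alternative 1:** The cut is at C4–C5 and C1–C10, made in the forward sense by a [2+2] photocycloaddition of a 3-methylcyclohexenone with a cyclobutene ester to give the tricyclic keto ester A1. The ten-membered ring is the perimeter of A1 and is released by cleaving the two internal cyclobutane bonds. Its merit is that the medium ring arises by fragmentation and not by end-to-end closure, so no entropic penalty is paid, and C8 and the C10 methyl are in place early. In this respect it is more reliable than a ten-membered aldol. Its weak points for this target are several. The regiochemistry of the photoaddition is not secured. The thermal opening gives 1,5-dienes that can undergo Cope rearrangement at the temperature needed. The ester carbon must be reduced to the C15 methyl. The whole butenolide with C13, the C6 oxygen and both epoxides would have to be added to a flexible cyclodecadiene by substrate control. The chosen plan concedes the safer ring formation but sets C4, C8 and C1/C10 before cyclisation and creates C5, C6 and the lactone in the ring-forming step itself.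

**Alternative 2:** The forward key step is a Wharton fragmentation of a cis-fused hydroazulenol monotosylate, which cleaves C6–C10 and gives the cyclodecadienone A2. Its merits are real. The antiperiplanar fragmentation fixes the E geometry of C1=C10, the ring forms without high dilution, and the 4Z enone of A2 would accept a nucleophilic epoxidation to the cis-4,5-epoxide. On ring formation and alkene geometry it is equal or superior to the chosen plan. Its weakness is what A2 lacks: C11, C12 and C13. The butenolide would have to be annulated at C7 by enolate chemistry on a cyclodecadienone that is prone to transannular reactions. C6 would then be set by reduction on the medium ring, and the bicyclic precursor itself needs several stereocentres that do not survive into the target. Against this the chosen plan sets a convergent union of two simple fragments and the arrival of the complete, oxygenated butenolide before ring closure.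

**Alternative 3:** The cut is at C1–C2. 9-BBN hydroboration of a terminal vinyl group and intramolecular B-alkyl Suzuki–Miyaura coupling with an (E)-vinyl iodide (Pd(dppf)Cl2, Cs2CO3) would give the trienolide A3. A3 is closer to the target than the key product 22 of the chosen plan, since only two epoxidations and an ester exchange remain; in step count after ring closure this road is better. Its weak points are specific. The 13-acetoxymethyl butenolide is an allylic acetate and the C6 oxygen is a γ-acyloxy leaving group, and both can ionise with zerovalent palladium. The borane must distinguish the vinyl group from the lactone and the conjugated alkene. Reductive elimination to a strained (E)-cyclodecene competes with β-hydride elimination and dimerisation. C6 must be set beforehand on an open chain, and both epoxides are then introduced on the macrocycle, where facial and site selectivity between two trisubstituted alkenes rest on conformation only. The chosen plan accepts a less precedented ring closure, but it sets the 1,10-epoxide by reagent control on an open chain and derives the 4,5-epoxide stereospecifically from the aldol stereochemistry.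

Key step: step 15

Assumptions: germacrane numbering (ring C1–C10, butenolide carbons C11–C13) is used for positions in all intermediates, including open-chain ones. 3,4-Bis(hydroxymethyl)furan (5) and (R)-2-methylglycidol (28) are taken as commercial.

## Route

Step 1
Reactants: 1 (R)-linalool
Product: 2 (R)-linalyl 4-methoxybenzyl ether, (3R)-3-(4-methoxybenzyloxy)-3,7-dimethylocta-1,6-diene
Conditions: NaH, PMBCl, Bu4NI (cat.), DMF, 0 → 40 °C
Reagents that add atoms: 4-methoxybenzyl chloride, COc1ccc(CCl)cc1
Why: Williamson etherification of the tertiary alkoxide; the stereocentre (C4) is not touched, and the PMB ether is chosen because its oxygen can chelate magnesium in step 15 and is removed by DDQ without acid.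

Step 2
Reactants: 2 (R)-linalyl 4-methoxybenzyl ether
Product: 3 (2E,6R)-6-(4-methoxybenzyloxy)-2,6-dimethylocta-2,7-dien-1-ol
Conditions: SeO2 (0.5 equiv), t-BuOOH, salicylic acid (cat.), CH2Cl2, rt
Reagents that add atoms: tert-butyl hydroperoxide, CC(C)(C)OO (oxygen atom, relayed through selenium dioxide, O=[Se]=O)
Why: Riley allylic oxidation; the ene reaction and [2,3]-sigmatropic shift occur at the more substituted alkene terminus and select the (E)-methyl group, which fixes the E geometry of the future C1=C10 bond, while the vinyl group has no allylic hydrogen.

Step 3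
Reactants: 3 (2E,6R)-6-(4-methoxybenzyloxy)-2,6-dimethylocta-2,7-dien-1-ol
Product: 4 (2E,6R)-1-bromo-6-(4-methoxybenzyloxy)-2,6-dimethylocta-2,7-diene
Conditions: CBr4, PPh3, CH2Cl2, 0 °C
Reagents that add atoms: carbon tetrabromide, BrC(Br)(Br)Br
Why: Appel bromination of a primary allylic alcohol under neutral conditions, which should proceed without allylic transposition or loss of alkene geometry.

Step 4
Reactants: 5 3,4-bis(hydroxymethyl)furan
Product: 6 {4-[(4-methoxybenzyloxy)methyl]furan-3-yl}methanol
Conditions: NaH (1.0 equiv), PMBCl (1.0 equiv), Bu4NI (cat.), THF, 0 °C → rt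
Reagents that add atoms: 4-methoxybenzyl chloride, COc1ccc(CCl)cc1
Why: Statistical mono-etherification of a symmetrical diol through its mono-alkoxide; the protected arm becomes C13 and the free arm C8.

Step 5
Reactants: 6 {4-[(4-methoxybenzyloxy)methyl]furan-3-yl}methanol
Product: 7 4-[(4-methoxybenzyloxy)methyl]furan-3-carbaldehyde
Conditions: MnO2, CH2Cl2, rt
Reagents that add atoms: none
Why: MnO2 oxidises the furylic (benzylic-type) alcohol selectively to the aldehyde and leaves the electron-rich furan and the PMB ether alone.

Step 6
Reactants: 7 4-[(4-methoxybenzyloxy)methyl]furan-3-carbaldehyde; 8 propane-1,3-dithiol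
Product: 9 2-{4-[(4-methoxybenzyloxy)methyl]furan-3-yl}-1,3-dithiane
Conditions: BF3·OEt2 (cat.), CH2Cl2, −30 °C
Reagents that add atoms: none
Why: Lewis acid-catalysed dithioacetalisation of an aromatic aldehyde; a catalytic amount of acid at low temperature should spare the furan and the PMB ether.

Step 7
Reactants: 9 2-{4-[(4-methoxybenzyloxy)methyl]furan-3-yl}-1,3-dithiane; 4 (2E,6R)-1-bromo-6-(4-methoxybenzyloxy)-2,6-dimethylocta-2,7-diene
Product: 11 2-{4-[(4-methoxybenzyloxy)methyl]furan-3-yl}-2-[(2E,6R)-6-(4-methoxybenzyloxy)-2,6-dimethylocta-2,7-dien-1-yl]-1,3-dithiane, via lithiated dithiane 10 (not isolated)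
Conditions: n-BuLi, THF, −78 → −30 °C; then 4, −78 → −20 °C
Reagents that add atoms: none
Why: Corey–Seebach alkylation; the aryl-stabilised dithiane C–H is several pK units more acidic than the furan α-hydrogens and the ether benzylic hydrogens, and the soft, bulky anion displaces the primary allylic bromide at carbon (C8–C9 bond) with the alkene geometry retained.

Step 8
Reactants: 11 furyl allyl dithiane
Product: 12 (3E,7R)-7-(4-methoxybenzyloxy)-1-{4-[(4-methoxybenzyloxy)methyl]furan-3-yl}-3,7-dimethylnona-3,8-dien-1-one
Conditions: MeI, CaCO3, MeCN/H2O (9:1), 45 °C
Reagents that add atoms: water, O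
Why: Alkylative dithiane hydrolysis via the S-methylsulfonium ion; these non-oxidising, carbonate-buffered conditions avoid furan oxidation or mercuration and should not move the β,γ-alkene into conjugation.

Step 9
Reactants: 12 furyl ketone
Product: 13 (1S,3E,7R)-7-(4-methoxybenzyloxy)-1-{4-[(4-methoxybenzyloxy)methyl]furan-3-yl}-3,7-dimethylnona-3,8-dien-1-ol
Conditions: (R)-2-methyl-CBS-oxazaborolidine (0.2 equiv), catecholborane, toluene, −78 °C
Reagents that add atoms: none
Why: Corey–Bakshi–Shibata reduction; the furyl group is the large substituent and the allylic methylene the small one, so the (R)-catalyst, which gives (S)-carbinols from aryl alkyl ketones, should set 8S, and catecholborane at low temperature does not hydroborate the alkenes.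

Step 10
Reactants: 13 (1S)-furyl carbinol
Product: 14 tert-butyldimethylsilyl ether of 13
Conditions: TBSOTf, 2,6-lutidine, CH2Cl2, −78 °C
Reagents that add atoms: tert-butyldimethylsilyl triflate, CC(C)(C)[Si](C)(C)OS(=O)(=O)C(F)(F)F
Why: Standard silylation of a hindered secondary alcohol; the bulky silyl ether also increases the steric difference between the two furan α-positions for step 11.

Step 11
Reactants: 14 silyl-protected furan
Product: 17 4-[(1S,3E,7R)-1-(tert-butyldimethylsilyloxy)-7-(4-methoxybenzyloxy)-3,7-dimethylnona-3,8-dien-1-yl]-3-[(4-methoxybenzyloxy)methyl]furan-2(5H)-one, via furan endoperoxide 15 (not isolated), via 5-hydroxybutenolide 16 (not isolated)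
Conditions: O2, hν (visible), tetraphenylporphyrin (cat.), i-Pr2NEt, CH2Cl2, −78 °C; then NaBH4, MeOH, 0 °C; pH 3 work-up
Reagents that add atoms: dioxygen, O=O
Why: Singlet oxygen adds [4+2] to the furan much faster than it undergoes the ene reaction with the trisubstituted alkene at −78 °C; the hindered amine removes the less hindered bridgehead hydrogen of 15 (at C12, next to the CH2OPMB arm) in a Kornblum–DeLaMare fragmentation, so C12 becomes the carbonyl, and borohydride reduction of the open aldehyde form of 16 followed by relactonisation gives the butenolide.

Step 12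
Reactants: 17 butenolide diene
Product: 18 (1R,10R)-1,10-epoxide of 17
Conditions: D-fructose-derived Shi ketone (0.3 equiv), KHSO5 (Oxone), K2CO3, Bu4NHSO4, MeCN/CH2(OMe)2/aq. Na2B4O7 buffer, 0 °C
Reagents that add atoms: potassium peroxymonosulfate, [K+].[O-]S(=O)(=O)OO
Why: Shi epoxidation through the spiro transition state; the D-fructose-derived dioxirane converts (E)-trisubstituted alkenes into (R,R)-epoxides, here 1R,10R with the trans geometry given by the alkene, while the hindered vinyl group and the electron-poor butenolide alkene react far more slowly.

Step 13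
Reactants: 18 epoxy butenolide
Product: 20 5,6-seco C5 aldehyde (2-(4-methoxybenzyloxy)-2-methyl aldehyde, 1R,4R,8S,10R), via vicinal diol 19 (not isolated)
Conditions: OsO4 (cat.), NaIO4, 2,6-lutidine, dioxane/H2O (3:1), rt
Reagents that add atoms: osmium tetroxide, O=[Os](=O)(=O)=O (catalytic oxygen carrier); sodium periodate, [Na+].[O-]I(=O)(=O)=O
Why: Lemieux–Johnson cleavage; with C1=C10 now an epoxide the vinyl group is the only electron-rich alkene, the conjugated tetrasubstituted butenolide alkene is inert to OsO4, and the aldehyde formed has no α-hydrogen, so C4 cannot epimerise.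

Step 14
Reactants: 20 butenolide aldehyde
Product: 21 2-(triisopropylsilyloxy)furan aldehyde (key-step precursor)
Conditions: TIPSOTf, Et3N, CH2Cl2, −78 → 0 °C
Reagents that add atoms: triisopropylsilyl triflate, CC(C)[Si](C(C)C)(C(C)C)OS(=O)(=O)C(F)(F)F
Why: Soft enolisation of the butenolide (O-silylation, then loss of a C6 hydrogen) gives the aromatic 2-silyloxyfuran; the aldehyde cannot form a silyl enol ether, and excess amine at low temperature should keep the triflate from activating the epoxide.

Step 15
Reactants: 21 2-(triisopropylsilyloxy)furan aldehyde
Product: 22 (1R,4R,5R,6S,8S,10R)-8-(tert-butyldimethylsilyloxy)-1,10-epoxy-5-hydroxy-4,13-bis(4-methoxybenzyloxy)germacr-7(11)-en-12,6-olide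
Conditions: MgBr2·OEt2 (3 equiv), CH2Cl2, −78 → −30 °C, syringe-pump addition of 21 (final 1 mM); aq. NaHCO3
Reagents that add atoms: none
Why: MgBr2 binds the aldehyde oxygen and the C4 PMB ether oxygen in a five-membered chelate, the electron-rich free 5-position of the silyloxyfuran (C6) adds to the activated carbonyl, and loss of silicon from the resulting oxocarbenium ion restores the lactone carbonyl as the C7=C11 butenolide. The closest known reaction type is the chelation-controlled vinylogous Mukaiyama aldol of 2-silyloxyfurans with α-alkoxy aldehydes and its intramolecular form, which is known for five- to eight-membered carbocycles; the ten-membered closure is an extension in ring size. The ring closes by 10-exo-trig carbonyl addition with the enol double bond inside the new ring, and the flat furan and the trans-epoxide remove four rotors from the chain. C5 is controlled by the chelate: the C3 tether and the C4 methyl flank the chelate plane and C6 adds on the methyl face, anti to the tether, which gives the 4,5-syn arrangement (5R) required for the cis-epoxide after inversion; a ten-membered ring can accommodate the resulting near-antiperiplanar C3–C4–C5–C6 torsion. C6 is controlled relative to C5 by the open transition state in which the furan ring turns away from the aldehyde substituent, the usual syn preference of Lewis acid-promoted silyloxyfuran aldols, and this gives 6S. The step needs γ- over α-attack, secured because C11 is fully substituted; ring closure over oligomerisation, secured by slow addition at high dilution; and activation of the aldehyde over the epoxide, secured by a Lewis acid that is strong only as a chelate and is used cold.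

Step 16
Reactants: 22 macrocyclic aldol
Product: 23 5-O-methanesulfonate of 22
Conditions: Ms2O, pyridine, DMAP (cat.), CH2Cl2, 0 °C
Reagents that add atoms: methanesulfonic anhydride, CS(=O)(=O)OS(C)(=O)=O
Why: Sulfonylation of the only free hydroxyl; pyridine is too weak a base to remove the acidic C6 hydrogen, so β-elimination toward the butenolide should not start here.

Step 17
Reactants: 23 mesylate
Product: 24 (1R,4R,5R,6S,8S,10R)-8-(tert-butyldimethylsilyloxy)-1,10-epoxy-4,13-dihydroxy-5-(methanesulfonyloxy)germacr-7(11)-en-12,6-olide
Conditions: DDQ, CH2Cl2/pH 7 phosphate buffer (10:1), 0 °C → rt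
Reagents that add atoms: none
Why: Oxidative cleavage of both PMB ethers by benzylic hydride abstraction and hydrolysis of the oxocarbenium ions; the buffered, neutral medium leaves the epoxide, the mesylate and the silyl ether intact.

Step 18
Reactants: 24 hydroxy mesylate
Product: 25 (1R,4R,5S,6S,8S,10R)-8-(tert-butyldimethylsilyloxy)-1,10:4,5-diepoxy-13-hydroxygermacr-7(11)-en-12,6-olide
Conditions: K2CO3, MeOH, 0 °C
Reagents that add atoms: none
Why: Intramolecular Williamson (3-exo-tet) displacement of the C5 mesylate by the C4 alkoxide; inversion at C5 (5R to 5S) turns the 4,5-syn diol derivative into the cis-epoxide, and a mild protic base is used to disfavour deprotonation at C6.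

Step 19
Reactants: 25 diepoxy alcohol
Product: 26 13-acetate of 25
Conditions: Ac2O, pyridine, DMAP (cat.), CH2Cl2, 0 °C
Reagents that add atoms: acetic anhydride, CC(=O)OC(C)=O
Why: Acetylation of the only free (primary) hydroxyl under mild conditions; the acetate is introduced only now because it would act as a vinylogous leaving group at the silyloxyfuran stage.

Step 20
Reactants: 26 silyl ether acetate
Product: 27 (1R,4R,5S,6S,8S,10R)-13-acetoxy-1,10:4,5-diepoxy-8-hydroxygermacr-7(11)-en-12,6-olide
Conditions: Bu4NF, AcOH (1:1), THF, 0 °C → rt
Reagents that add atoms: none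
Why: Fluoride desilylation buffered with acetic acid, so that neither the acetate nor the epoxides meet free alkoxide or HF, and the released C8 hydroxyl is not left under basic conditions in which it could translactonise.

Step 21
Reactants: 28 (R)-2-methylglycidol
Product: 29 (S)-2-methyloxirane-2-carboxylic acid
Conditions: RuCl3·xH2O (cat.), NaIO4, MeCN/EtOAc/H2O, 0 °C → rt
Reagents that add atoms: water, O
Why: RuO4-catalysed oxidation of a primary alcohol to the acid, well established for epoxy alcohols; the quaternary stereocentre cannot epimerise, and the descriptor changes from R to S only because the carboxyl group outranks the ring methylene.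

Step 22
Reactants: 27 C8 alcohol; 29 (S)-2-methyloxirane-2-carboxylic acid
Product: 31 target, (1R,4R,5S,6S,8S,10R)-13-acetoxy-1,10:4,5-diepoxy-8-[(2S)-2-methyloxirane-2-carbonyloxy]germacr-7(11)-en-12,6-olide, via mixed anhydride 30 (not isolated)
Conditions: 29, 2,4,6-trichlorobenzoyl chloride, Et3N, THF, 0 °C; then 27, DMAP, toluene, rt
Reagents that add atoms: none
Why: Yamaguchi esterification; the mixed anhydride and DMAP transfer the hindered quaternary acyl group to the hindered secondary alcohol under nearly neutral conditions with retention at C8, and no free chloride or strong base meets the three epoxides.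

## Compound list

1 | (R)-linalool | CC(C)=CCC[C@@](C)(O)C=C | starting material
2 | (R)-linalyl 4-methoxybenzyl ether | CC(C)=CCC[C@@](C)(OCc1ccc(OC)cc1)C=C | intermediate
3 | (2E,6R)-6-(4-methoxybenzyloxy)-2,6-dimethylocta-2,7-dien-1-ol | OC/C(C)=C/CC[C@@](C)(OCc1ccc(OC)cc1)C=C | intermediate
4 | (2E,6R)-1-bromo-6-(4-methoxybenzyloxy)-2,6-dimethylocta-2,7-diene | BrC/C(C)=C/CC[C@@](C)(OCc1ccc(OC)cc1)C=C | intermediate
5 | 3,4-bis(hydroxymethyl)furan | OCc1cocc1CO | starting material
6 | {4-[(4-methoxybenzyloxy)methyl]furan-3-yl}methanol | OCc1cocc1COCc1ccc(OC)cc1 | intermediate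
7 | 4-[(4-methoxybenzyloxy)methyl]furan-3-carbaldehyde | O=Cc1cocc1COCc1ccc(OC)cc1 | intermediate
8 | propane-1,3-dithiol | SCCCS | starting material
9 | 2-{4-[(4-methoxybenzyloxy)methyl]furan-3-yl}-1,3-dithiane | COc1ccc(COCc2cocc2C2SCCCS2)cc1 | intermediate
10 | 2-lithio derivative of 9 | COc1ccc(COCc2cocc2C2([Li])SCCCS2)cc1 | intermediate (not isolated)
11 | 2-furyl-2-[(2E,6R)-6-(4-methoxybenzyloxy)-2,6-dimethylocta-2,7-dien-1-yl]-1,3-dithiane | COc1ccc(COCc2cocc2C2(C/C(C)=C/CC[C@@](C)(OCc3ccc(OC)cc3)C=C)SCCCS2)cc1 | intermediate
12 | (3E,7R)-furyl ketone | COc1ccc(COCc2cocc2C(=O)C/C(C)=C/CC[C@@](C)(OCc2ccc(OC)cc2)C=C)cc1 | intermediate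
13 | (1S,3E,7R)-furyl carbinol (8S) | COc1ccc(COCc2cocc2[C@@H](O)C/C(C)=C/CC[C@@](C)(OCc2ccc(OC)cc2)C=C)cc1 | intermediate
14 | tert-butyldimethylsilyl ether of 13 | COc1ccc(COCc2cocc2[C@@H](O[Si](C)(C)C(C)(C)C)C/C(C)=C/CC[C@@](C)(OCc2ccc(OC)cc2)C=C)cc1 | intermediate
15 | furan 2,5-endoperoxide of 14 (mixture at the bridgeheads) | COc1ccc(COCC2=C([C@@H](O[Si](C)(C)C(C)(C)C)C/C(C)=C/CC[C@@](C)(OCc3ccc(OC)cc3)C=C)C3OOC2O3)cc1 | intermediate (not isolated)
16 | 5-hydroxybutenolide (C12 carbonyl, C6 hemiacetal, mixture at C6) | COc1ccc(COCC2=C([C@@H](O[Si](C)(C)C(C)(C)C)C/C(C)=C/CC[C@@](C)(OCc3ccc(OC)cc3)C=C)C(O)OC2=O)cc1 | intermediate (not isolated)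
17 | 3-(PMB-oxymethyl)-4-substituted furan-2(5H)-one (8S, 4R, 1(10)E) | COc1ccc(COCC2=C([C@@H](O[Si](C)(C)C(C)(C)C)C/C(C)=C/CC[C@@](C)(OCc3ccc(OC)cc3)C=C)COC2=O)cc1 | intermediate
18 | (1R,10R)-epoxy butenolide | COc1ccc(COCC2=C([C@@H](O[Si](C)(C)C(C)(C)C)C[C@@]3(C)O[C@@H]3CC[C@@](C)(OCc3ccc(OC)cc3)C=C)COC2=O)cc1 | intermediate
19 | vicinal diol from the vinyl group of 18 (mixture at the new carbinol) | COc1ccc(COCC2=C([C@@H](O[Si](C)(C)C(C)(C)C)C[C@@]3(C)O[C@@H]3CC[C@@](C)(OCc3ccc(OC)cc3)C(O)CO)COC2=O)cc1 | intermediate (not isolated)
20 | 5,6-seco C5 aldehyde with butenolide (1R,4R,8S,10R) | COc1ccc(COCC2=C([C@@H](O[Si](C)(C)C(C)(C)C)C[C@@]3(C)O[C@@H]3CC[C@@](C)(OCc3ccc(OC)cc3)C=O)COC2=O)cc1 | intermediate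
21 | 2-(triisopropylsilyloxy)furan aldehyde (key-step precursor) | COc1ccc(COCc2c(O[Si](C(C)C)(C(C)C)C(C)C)occ2[C@@H](O[Si](C)(C)C(C)(C)C)C[C@@]2(C)O[C@@H]2CC[C@@](C)(OCc2ccc(OC)cc2)C=O)cc1 | intermediate
22 | (1R,4R,5R,6S,8S,10R)-8-(TBS-oxy)-1,10-epoxy-5-hydroxy-4,13-bis(PMB-oxy)germacr-7(11)-en-12,6-olide (key-step product) | COc1ccc(COCC2=C3[C@@H](O[Si](C)(C)C(C)(C)C)C[C@@]4(C)O[C@@H]4CC[C@@](C)(OCc4ccc(OC)cc4)[C@H](O)[C@H]3OC2=O)cc1 | intermediate
23 | 5-O-methanesulfonate of 22 | COc1ccc(COCC2=C3[C@@H](O[Si](C)(C)C(C)(C)C)C[C@@]4(C)O[C@@H]4CC[C@@](C)(OCc4ccc(OC)cc4)[C@H](OS(C)(=O)=O)[C@H]3OC2=O)cc1 | intermediate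
24 | 4,13-diol 5-mesylate | OCC1=C2[C@@H](O[Si](C)(C)C(C)(C)C)C[C@@]3(C)O[C@@H]3CC[C@@](C)(O)[C@H](OS(C)(=O)=O)[C@H]2OC1=O | intermediate
25 | (1R,4R,5S,6S,8S,10R)-8-(TBS-oxy)-1,10:4,5-diepoxy-13-hydroxygermacr-7(11)-en-12,6-olide | OCC1=C2[C@@H](O[Si](C)(C)C(C)(C)C)C[C@@]3(C)O[C@@H]3CC[C@@]3(C)O[C@H]3[C@H]2OC1=O | intermediate
26 | 13-acetate of 25 | CC(=O)OCC1=C2[C@@H](O[Si](C)(C)C(C)(C)C)C[C@@]3(C)O[C@@H]3CC[C@@]3(C)O[C@H]3[C@H]2OC1=O | intermediate
27 | 13-acetoxy-1,10:4,5-diepoxy-8-hydroxygermacr-7(11)-en-12,6-olide | CC(=O)OCC1=C2[C@@H](O)C[C@@]3(C)O[C@@H]3CC[C@@]3(C)O[C@H]3[C@H]2OC1=O | intermediate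
28 | (R)-2-methylglycidol, (2R)-(2-methyloxiran-2-yl)methanol | OC[C@]1(C)CO1 | starting material
29 | (S)-2-methyloxirane-2-carboxylic acid | OC(=O)[C@]1(C)CO1 | intermediate
30 | mixed anhydride of 29 with 2,4,6-trichlorobenzoic acid | O=C(OC(=O)c1c(Cl)cc(Cl)cc1Cl)[C@]1(C)CO1 | intermediate (not isolated)
31 | target | CC(=O)OCC1=C2[C@@H](OC(=O)[C@]3(C)CO3)C[C@@]3(C)O[C@@H]3CC[C@@]3(C)O[C@H]3[C@H]2OC1=O | target

## Step count and risks

Total: 22 steps. Longest linear sequence: 18 steps (steps 1–3, 7–20 and 22, from (R)-linalool).

**Step 15 (key step).** Three processes can defeat it. Intermolecular aldol addition may outrun the strained ten-membered closure. Ring strain may override the chelate and direct attack to the other aldehyde face. Bromide or the tethered furan may open the magnesium-activated trisubstituted epoxide. Fallback: a direct aldol without the silyl dienol ether, setting out from butenolide aldehyde 20 and returning at 22. Soft enolisation with MgBr2·OEt2 and i-Pr2NEt in CH2Cl2 would place the magnesium furanolate and the chelated aldehyde on the same metal, so the C5–C6 bond would form through a closed, templated transition state. This fallback makes no new compound.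

**Step 11.** The hindered base may abstract the C6 bridgehead hydrogen and give the regioisomeric lactone, or singlet oxygen may undergo the ene reaction with the C1=C10 alkene. Fallback: from furan 14, deprotonation with LiTMP in the presence of isopropoxy pinacolborane (in situ trapping) should metalate the less hindered, ether-flanked α-position and give the furan-2-yl pinacol boronate F1. Oxidation with NaBO3·4H2O and equilibration with Et3N would return to 17.

**Step 18.** The alkoxide or carbonate may remove the acidic C6 hydrogen, so that E1cB loss of the mesylate toward the butenolide (a γ-ylidene butenolide) competes with displacement. Fallback: avoid the mesylate and the base. From 22, DDQ would give the 4,5,13-triol F2. Selective acetylation of the primary hydroxyl (AcCl, 2,4,6-collidine, −78 °C) would give the diol acetate F3. Mitsunobu cyclodehydration (PPh3, DIAD, toluene) would then activate the secondary C5 hydroxyl as its oxyphosphonium ion and close the epoxide with inversion, returning to the route at 26.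

**Step 22.** Acyl transfer to the hindered C8 hydroxyl may be slow. The free hydroxyl could then translactonise to the 8,12-olide, or the activated glycidic acid could decompose. Fallback: from 27, EDC·HCl/DMAP coupling with the more robust, commercial (R)-3-bromo-2-hydroxy-2-methylpropanoic acid (OC(=O)[C@](O)(C)CBr) would give the bromohydrin ester F4. Ag2O in MeCN would then close the oxirane without base at the unchanged stereocentre and arrive at 31.

## Further compounds

F0 | step 15 | none | none
F1 | step 11 | pinacol boronate at C12 of furan 14 | COc1ccc(COCc2c(B3OC(C)(C)C(C)(C)O3)occ2[C@@H](O[Si](C)(C)C(C)(C)C)C/C(C)=C/CC[C@@](C)(OCc2ccc(OC)cc2)C=C)cc1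
F2 | step 18 | (1R,4R,5R,6S,8S,10R)-8-(TBS-oxy)-1,10-epoxy-4,5,13-trihydroxygermacr-7(11)-en-12,6-olide | OCC1=C2[C@@H](O[Si](C)(C)C(C)(C)C)C[C@@]3(C)O[C@@H]3CC[C@@](C)(O)[C@H](O)[C@H]2OC1=O
F3 | step 18 | 13-acetate of F2 | CC(=O)OCC1=C2[C@@H](O[Si](C)(C)C(C)(C)C)C[C@@]3(C)O[C@@H]3CC[C@@](C)(O)[C@H](O)[C@H]2OC1=O
F4 | step 22 | 8-O-[(2R)-3-bromo-2-hydroxy-2-methylpropanoyl] ester of 27 | CC(=O)OCC1=C2[C@@H](OC(=O)[C@](O)(C)CBr)C[C@@]3(C)O[C@@H]3CC[C@@]3(C)O[C@H]3[C@H]2OC1=O
A1 | alternative 1 | cis,anti,cis tricyclic keto ester photoadduct | O=C1C[C@@H](O[Si](C)(C)C(C)(C)C)C[C@]2(C)[C@H]1[C@@]1(C(=O)OC)CC[C@H]12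
A2 | alternative 2 | 8-(tert-butyldimethylsilyloxy)germacra-1(10)E,4Z-dien-6-one | O=C1C[C@@H](O[Si](C)(C)C(C)(C)C)C/C(C)=C/CC/C(C)=C\1
A3 | alternative 3 | 13-acetoxy-8-(tert-butyldimethylsilyloxy)germacra-1(10)E,4Z,7(11)-trien-12,6-olide | CC(=O)OCC1=C2[C@@H](O[Si](C)(C)C(C)(C)C)C/C(C)=C/CC/C(C)=C\[C@H]2OC1=O
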